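**Retrosynthetic overview**
1. Feature: in the ten-membered carbocycle C1–C10 the two trans-epoxides sit at C1–C10 and C4–C5, so C5 and C10 face each other across the ring. An imaginary transannular C5–C10 bond turns the macrocycle into the trans-decalin (rings A and B) of a eudesmanolide, with C6 and C8 on a rigid chair beside the butenolide ring.
2. Endgame: both epoxides come from the 1(10)E,4E-diene by attack on the outer alkene faces, and that diene comes from the 1(10)E,2Z,4E-triene by saturating only C2=C3.
3. Key disconnection: the triene comes from a 5αH-eudesma-1,3-diene by photochemical 6π ring opening, which cleaves C5–C10.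
4. The eudesmadiene comes from α-santonin. Ring A goes dienone → trans-fused Δ1-3-ketone → 3β-ol → 1,3-diene. The lactone goes α-methylene lactone → 11,13-diol → 13-acetoxy-7(11)-butenolide. C8–O comes from allylic hydroxylation (8β) and Mitsunobu inversion with the epoxy acid from (R)-2-methylglycidol, whose oxirane is later opened by chloride.
5. Ring order: rings A and B and the lactone ring arrive with santonin, the ten-membered ring is unveiled in the key step, and the two oxiranes are closed last.

Key step: step 15

Remark: eudesmane/germacrane numbering is used throughout, with α/β referring to the usual orientation (C14 is β). The C2 configuration of the bis-selenide and bis-selenoxide (drawn 2α) and the chirality at selenium do not matter, because both are erased on elimination.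

Step 1
Reactants: 1 α-santonin
Product: 3 α-tetrahydrosantonin (4α-methyl-3-oxo-5αH,11βH-eudesman-12,6α-olide), via 4-epi-tetrahydrosantonin 2 (not isolated)
Conditions: H2 (1 atm), 10% Pd/C, EtOAc, rt; filter; then p-TsOH·H2O (cat.), CHCl3, rt
Reagents that add atoms: none
Why: Heterogeneous catalytic hydrogenation adds hydrogen to both enone alkenes from the α face, opposite the angular 10β-methyl, which sets 5α-H (trans-decalin) and first leaves the C4 methyl axial (4β) in 2, and acid-catalysed enolisation of the 3-ketone then equilibrates C4 to the equatorial 4α-methyl epimer 3 while C6, C7, C10 and C11 are untouched.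

Step 2
Reactants: 3 α-tetrahydrosantonin
Product: 4 2α,11β-bis(phenylselanyl)-4α-methyl-3-oxo-5αH-eudesman-12,6α-olide
Conditions: LiN(iPr)2 (LDA, 2.5 equiv), THF, −78 °C; PhSeCl (2.5 equiv), −78 → −40 °C
Reagents that add atoms: benzeneselenenyl chloride, Cl[Se]c1ccccc1
Why: α-Selenenylation of a kinetic bis-enolate: LiN(iPr)2 removes the less hindered ketone α-hydrogen at C2 (C4 is tertiary and next to the ring fusion) and 11-H of the lactone, and PhSeCl is taken up at C2 and, anti to the pseudo-axial 7α-H, on the β face of C11, both new centres being erased in step 3.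

Step 3
Reactants: 4 bis-selenide
Product: 6 4α-methyl-3-oxo-5αH-eudesma-1,11(13)-dien-12,6α-olide, via bis-selenoxide 5 (not isolated)
Conditions: 30% aq. H2O2, pyridine, CH2Cl2, 0 °C → rt
Reagents that add atoms: none
Why: Selenoxide syn elimination: the C2 selenoxide removes a C1 hydrogen to give the Δ1-enone, and the 11β-selenoxide finds no syn hydrogen on C7 (7-H is α) and therefore removes a C13 hydrogen to give only the exocyclic α-methylene lactone.

Step 4
Reactants: 6 Δ1-enone α-methylene lactone
Product: 7 11β,13-dihydroxy-4α-methyl-3-oxo-5αH-eudesm-1-en-12,6α-olide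
Conditions: OsO4 (2 mol %), NMO (1.1 equiv), acetone/H2O, 0 °C
Reagents that add atoms: N-methylmorpholine N-oxide, C[N+]1([O-])CCOCC1; water, O
Why: Catalytic OsO4/NMO syn dihydroxylation: the unhindered 1,1-disubstituted C11=C13 alkene reacts ahead of the more electron-poor C1=C2 enone alkene, which is shielded by quaternary C10, and approach anti to the pseudo-axial 7α-H (the face also preferred in step 2) places the tertiary hydroxyl 11β and C13 11α.

Step 5
Reactants: 7 11β,13-diol
Product: 8 13-acetoxy-11β-hydroxy-4α-methyl-3-oxo-5αH-eudesm-1-en-12,6α-olide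
Conditions: Ac2O (1.1 equiv), pyridine, CH2Cl2, 0 °C
Reagents that add atoms: acetic anhydride, CC(=O)OC(C)=O
Why: Chemoselective O-acetylation: without an acyl-transfer catalyst the primary 13-OH is esterified while the hindered tertiary α-hydroxy-lactone OH at C11 stays free.

Step 6
Reactants: 8 13-acetoxy-11β-ol
Product: 9 13-acetoxy-4α-methyl-3-oxo-5αH-eudesma-1,7(11)-dien-12,6α-olide
Conditions: SOCl2 (1.5 equiv), pyridine, 0 °C
Reagents that add atoms: none
Why: Anti E2 dehydration of a tertiary alcohol with SOCl2/pyridine: the activated 11β-oxygen is antiperiplanar to the pseudo-axial 7α-H, so loss of these two groups gives the tetrasubstituted, conjugated C7=C11 butenolide in preference to the C11=C13 enol acetate, and C6 is not touched.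

Step 7
Reactants: 9 enone butenolide
Product: 10 13-acetoxy-3β-hydroxy-4α-methyl-5αH-eudesma-1,7(11)-dien-12,6α-olide
Conditions: NaBH4, CeCl3·7H2O, MeOH, −78 → −40 °C
Reagents that add atoms: none
Why: Luche 1,2-reduction: the CeCl3-modified borohydride attacks only the ketone carbonyl (the tetrasubstituted butenolide and the esters are inert at low temperature) along the axial α trajectory, away from the 10β-methyl, and sets the equatorial 3β-alcohol.

Step 8
Reactants: 10 3β-allylic alcohol
Product: 11 13-acetoxy-3β-(tert-butyldimethylsilyloxy)-4α-methyl-5αH-eudesma-1,7(11)-dien-12,6α-olide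
Conditions: TBSCl, imidazole, CH2Cl2/DMF, 0 °C → rt
Reagents that add atoms: tert-butyldimethylsilyl chloride, CC(C)(C)[Si](C)(C)Cl
Why: Silyl ether formation masks the ring A alcohol so that C3 is neither oxidised in step 9 nor esterified in step 11, and imidazole is too weak a base to deprotonate 6-H of the butenolide.

Step 9
Reactants: 11 3β-silyl ether
Product: 12 13-acetoxy-8β-hydroxy-3β-(tert-butyldimethylsilyloxy)-4α-methyl-5αH-eudesma-1,7(11)-dien-12,6α-olide
Conditions: SeO2 (1.5 equiv), 1,4-dioxane, 80–90 °C
Reagents that add atoms: selenium dioxide, O=[Se]=O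
Why: Riley allylic hydroxylation γ to an enoate: the ene reaction places selenium on C11 (the α-carbon and more nucleophilic alkene terminus) and removes the axial 8β-H, the only unoxygenated allylic C–H aligned with the π system (6-H and the C13 hydrogens sit on acyloxy-bearing carbons, and the ring A alkene offers only the hindered, silyloxy-bearing 3-H), and the suprafacial [2,3]-sigmatropic shift returns oxygen to the same β face, so the axial 8β-alcohol is expected.

Step 10
Reactants: 13 (R)-2-methylglycidol
Product: 14 (S)-2-methyloxirane-2-carboxylic acid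
Conditions: RuCl3·xH2O (2 mol %), NaIO4 (excess), MeCN/EtOAc/H2O, 0 °C → rt
Reagents that add atoms: water, O
Why: RuO4-catalysed oxidation (RuCl3/NaIO4) takes the primary alcohol through the aldehyde hydrate to the acid without touching the oxirane, and the quaternary centre keeps its spatial arrangement (the descriptor changes from R to S only because CO2H outranks the ring CH2).

Step 11
Reactants: 12 8β-allylic alcohol; 14 (S)-2-methyloxirane-2-carboxylic acid
Product: 15 13-acetoxy-8α-[(S)-2-methyloxirane-2-carbonyloxy]-3β-(tert-butyldimethylsilyloxy)-4α-methyl-5αH-eudesma-1,7(11)-dien-12,6α-olide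
Conditions: PPh3, DIAD, toluene, 0 °C → rt
Reagents that add atoms: 14 (S)-2-methyloxirane-2-carboxylic acid, OC(=O)[C@@]1(C)OC1
Why: Mitsunobu esterification: the activated axial 8β-oxygen of the allylic alcohol is displaced by the carboxylate of 14 in an SN2 process from the open α face, which inverts C8 to the required 8α (S) configuration and installs the side-chain skeleton in one operation, while the SN2′ terminus C11 is fully substituted and the quaternary C2′ centre is not involved.

Step 12
Reactants: 15 8α-epoxy ester silyl ether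
Product: 16 13-acetoxy-3β-hydroxy-8α-[(S)-2-methyloxirane-2-carbonyloxy]-4α-methyl-5αH-eudesma-1,7(11)-dien-12,6α-olide
Conditions: HF·pyridine, pyridine, THF, 0 °C → rt
Reagents that add atoms: none
Why: Fluoride-mediated desilylation under buffered, non-basic conditions frees 3β-OH while the electron-poor glycidate oxirane, the two allylic esters and the base-sensitive 13-acetoxybutenolide survive.

Step 13
Reactants: 16 3β-allylic alcohol
Product: 17 13-acetoxy-8α-[(S)-2-methyloxirane-2-carbonyloxy]-5αH-eudesma-1,3,7(11)-trien-12,6α-olide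
Conditions: Burgess reagent (MeO2CN(−)SO2N(+)Et3), toluene, 50 °C
Reagents that add atoms: none
Why: Burgess dehydration, a syn elimination eased by the allylic position: the 3β-oxygen and the axial 4β-H are cis, C4 carries the only β-hydrogen (C2 is vinylic and C10 quaternary), so only the homoannular C1=C2–C3=C4 diene can form with 5α-H intact, and the neutral medium spares oxirane, esters and butenolide.

Step 14
Reactants: 17 eudesmadiene epoxy ester
Product: 18 13-acetoxy-8α-[(R)-3-chloro-2-hydroxy-2-methylpropanoyloxy]-5αH-eudesma-1,3,7(11)-trien-12,6α-olide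
Conditions: LiCl, AcOH, THF, rt
Reagents that add atoms: lithium chloride, [Li+].[Cl-]
Why: Regioselective halide opening of a 2,2-disubstituted glycidic ester: chloride attacks the unhindered CH2 terminus in an SN2 sense, the C2′–O bond stays intact so C2′ keeps its arrangement (now R because CH2Cl outranks the carboxyl carbon), and the weak acid leaves the diene and the allylic esters alone.

Step 15
Reactants: 18 5αH-eudesma-1,3,7(11)-trienolide
Product: 19 13-acetoxy-8α-[(R)-3-chloro-2-hydroxy-2-methylpropanoyloxy]germacra-1(10)E,2Z,4E,7(11)-tetraen-12,6α-olide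
Conditions: hν (295–305 nm), quartz vessel, degassed Et2O/THF (ca. 2 mM), −40 °C, to the photostationary state; solution kept at ≤ −40 °C and used at once
Reagents that add atoms: none
Why: Selective excitation of the homoannular C1=C2–C3=C4 diene, whose long-wavelength band lies well to the red of the butenolide π–π* band, triggers a six-electron conrotatory electrocyclic ring opening that cleaves the C5–C10 σ bond shared by rings A and B. The closest known reaction type is the photochemical opening of trans-fused bicyclo[4.4.0]deca-2,4-dienes to (E,Z,E)-cyclodeca-1,3,5-trienes, the same pericyclic event as the provitamin D to previtamin D conversion. No ring is closed by bond formation: the ten-membered carbocycle C1–C10 appears because the bond common to the two six-membered rings is removed, while the butenolide ring stays intact. No stereocentre is created; orbital symmetry acting on the trans fusion (5α-H, 10β-CH3), together with least motion, swings the pseudo-equatorial C5–C6 and C10–C9 bonds outward and the axial 5-H and C14 inward, which fixes 1(10)E, 2Z and 4E and delivers the conformer with C14 and C15 both on the β face, and C6, C8 and C2′ are untouched. The step needs chromophore selectivity, secured by the wavelength window, and protection of 19 from thermal disrotatory re-closure to a cis-fused diene and from secondary photochemistry, secured by the low temperature, high dilution and immediate use.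

Step 16
Reactants: 19 (E,Z,E)-triene
Product: 20 13-acetoxy-8α-[(R)-3-chloro-2-hydroxy-2-methylpropanoyloxy]germacra-1(10)E,4E,7(11)-trien-12,6α-olide
Conditions: KO2CN=NCO2K (excess), AcOH, CH2Cl2/MeOH added to the cold photolysate, −50 → −20 °C
Reagents that add atoms: none
Why: Diimide reduction (concerted syn transfer of two hydrogens, generated cold from KO2CN=NCO2K and AcOH): the cis-1,2-disubstituted C2=C3 alkene is reduced much faster than the methyl-bearing trisubstituted C1=C10 and C4=C5 alkenes and the tetrasubstituted butenolide, no C–O or C–Cl hydrogenolysis can occur, and removal of the central alkene switches off thermal 6π re-closure.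

Step 17
Reactants: 20 germacra-1(10)E,4E-dienolide
Product: 21 target, 13-acetoxy-8α-[(R)-3-chloro-2-hydroxy-2-methylpropanoyloxy]-1β,10α:4α,5β-diepoxygermacr-7(11)-en-12,6α-olide
Conditions: DMDO (2.5 equiv), acetone/CH2Cl2, −20 → 0 °C
Reagents that add atoms: dimethyldioxirane, CC1(C)OO1
Why: Double epoxidation with neutral DMDO: the two trisubstituted E-alkenes stand roughly perpendicular to the mean ring plane in the crown conformer that has C14 and C15 on the β face (the C4=C5 orientation is locked by allylic 1,3-strain between C15 and the C6 substituents, with 6-H eclipsing the alkene), only their outer faces are open, syn addition to E-alkenes gives the trans-epoxides 1β,10α (1R,10R) and 4α,5β (4R,5R), the electron-poor butenolide alkene is inert, and the absence of acid prevents transannular cyclisation of the mono-epoxide.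

**Compound list**
1 | α-santonin (3-oxo-11βH-eudesma-1,4-dien-12,6α-olide) | C[C@H]1[C@@H]2CC[C@]3(C=CC(=O)C(C)=C3[C@H]2OC1=O)C | starting material
2 | 4-epi-tetrahydrosantonin (4β-methyl-3-oxo-5αH,11βH-eudesman-12,6α-olide) | C[C@H]1[C@@H]2CC[C@@]3(C)CCC(=O)[C@H](C)[C@@H]3[C@H]2OC1=O | intermediate
3 | α-tetrahydrosantonin (4α-methyl-3-oxo-5αH,11βH-eudesman-12,6α-olide) | C[C@H]1[C@@H]2CC[C@@]3(C)CCC(=O)[C@@H](C)[C@@H]3[C@H]2OC1=O | intermediate
4 | 2α,11β-bis(phenylselanyl)-4α-methyl-3-oxo-5αH-eudesman-12,6α-olide | C[C@@]1([Se]c4ccccc4)[C@@H]2CC[C@@]3(C)C[C@@H]([Se]c4ccccc4)C(=O)[C@@H](C)[C@@H]3[C@H]2OC1=O | intermediate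
5 | 2α,11β-bis(phenylseleninyl) analogue of 4 (bis-selenoxide) | C[C@@]1([Se](=O)c4ccccc4)[C@@H]2CC[C@@]3(C)C[C@@H]([Se](=O)c4ccccc4)C(=O)[C@@H](C)[C@@H]3[C@H]2OC1=O | intermediate
6 | 4α-methyl-3-oxo-5αH-eudesma-1,11(13)-dien-12,6α-olide | C=C1[C@@H]2CC[C@@]3(C)C=CC(=O)[C@@H](C)[C@@H]3[C@H]2OC1=O | intermediate
7 | 11β,13-dihydroxy-4α-methyl-3-oxo-5αH-eudesm-1-en-12,6α-olide | OC[C@@]1(O)[C@@H]2CC[C@@]3(C)C=CC(=O)[C@@H](C)[C@@H]3[C@H]2OC1=O | intermediate
8 | 13-acetoxy-11β-hydroxy-4α-methyl-3-oxo-5αH-eudesm-1-en-12,6α-olide | CC(=O)OC[C@@]1(O)[C@@H]2CC[C@@]3(C)C=CC(=O)[C@@H](C)[C@@H]3[C@H]2OC1=O | intermediate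
9 | 13-acetoxy-4α-methyl-3-oxo-5αH-eudesma-1,7(11)-dien-12,6α-olide | CC(=O)OCC1=C2CC[C@@]3(C)C=CC(=O)[C@@H](C)[C@@H]3[C@H]2OC1=O | intermediate
10 | 13-acetoxy-3β-hydroxy-4α-methyl-5αH-eudesma-1,7(11)-dien-12,6α-olide | CC(=O)OCC1=C2CC[C@@]3(C)C=C[C@H](O)[C@@H](C)[C@@H]3[C@H]2OC1=O | intermediate
11 | 3β-O-TBS ether of 10 | CC(=O)OCC1=C2CC[C@@]3(C)C=C[C@H](O[Si](C)(C)C(C)(C)C)[C@@H](C)[C@@H]3[C@H]2OC1=O | intermediate
12 | 8β-hydroxy derivative of 11 | CC(=O)OCC1=C2[C@H](O)C[C@@]3(C)C=C[C@H](O[Si](C)(C)C(C)(C)C)[C@@H](C)[C@@H]3[C@H]2OC1=O | intermediate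
13 | (R)-2-methylglycidol | OC[C@@]1(C)OC1 | starting material
14 | (S)-2-methyloxirane-2-carboxylic acid | OC(=O)[C@@]1(C)OC1 | intermediate
15 | 8α-[(S)-2-methyloxirane-2-carbonyloxy] derivative of 11 | CC(=O)OCC1=C2[C@@H](OC(=O)[C@@]4(C)OC4)C[C@@]3(C)C=C[C@H](O[Si](C)(C)C(C)(C)C)[C@@H](C)[C@@H]3[C@H]2OC1=O | intermediate
16 | 13-acetoxy-3β-hydroxy-8α-[(S)-2-methyloxirane-2-carbonyloxy]-4α-methyl-5αH-eudesma-1,7(11)-dien-12,6α-olide | CC(=O)OCC1=C2[C@@H](OC(=O)[C@@]4(C)OC4)C[C@@]3(C)C=C[C@H](O)[C@@H](C)[C@@H]3[C@H]2OC1=O | intermediate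
17 | 13-acetoxy-8α-[(S)-2-methyloxirane-2-carbonyloxy]-5αH-eudesma-1,3,7(11)-trien-12,6α-olide | CC(=O)OCC1=C2[C@@H](OC(=O)[C@@]4(C)OC4)C[C@@]3(C)C=CC=C(C)[C@@H]3[C@H]2OC1=O | intermediate
18 | 13-acetoxy-8α-[(R)-3-chloro-2-hydroxy-2-methylpropanoyloxy]-5αH-eudesma-1,3,7(11)-trien-12,6α-olide (key-step precursor) | CC(=O)OCC1=C2[C@@H](OC(=O)[C@@](C)(O)CCl)C[C@@]3(C)C=CC=C(C)[C@@H]3[C@H]2OC1=O | intermediate
19 | 13-acetoxy-8α-[(R)-3-chloro-2-hydroxy-2-methylpropanoyloxy]germacra-1(10)E,2Z,4E,7(11)-tetraen-12,6α-olide (key-step product) | CC(=O)OCC1=C2[C@@H](OC(=O)[C@@](C)(O)CCl)C/C(C)=C/C=C\C(C)=C\[C@H]2OC1=O | intermediate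
20 | 13-acetoxy-8α-[(R)-3-chloro-2-hydroxy-2-methylpropanoyloxy]germacra-1(10)E,4E,7(11)-trien-12,6α-olide | CC(=O)OCC1=C2[C@@H](OC(=O)[C@@](C)(O)CCl)C/C(C)=C/CC/C(C)=C/[C@H]2OC1=O | intermediate
21 | CNP0255009.1, (1R,4R,5R,6S,8S,10R,2′R)-13-acetoxy-8α-(3-chloro-2-hydroxy-2-methylpropanoyloxy)-1β,10α:4α,5β-diepoxygermacr-7(11)-en-12,6α-olide | CC(=O)OCC1=C2[C@@H](OC(=O)[C@@](C)(O)CCl)C[C@@]3(C)O[C@@H]3CC[C@@]3(C)O[C@@H]3[C@H]2OC1=O | target

Total step count: 17
Longest linear sequence: 16 steps (steps 1–9 and 11–17, from α-santonin)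

**Steps most likely to fail**

1. Step 15 (key step). The photoequilibrium may lie on the side of the bicyclic diene. The triene may be consumed by secondary photoreactions, such as E/Z isomerisation or a di-π-methane-type reorganisation across C4=C5–C6–C7=C11. It may also re-close thermally in the disrotatory sense during handling, and any diene left over is lost in step 16. The fallback sets out from 18 and comes back at 19. The irradiation is run in a closed loop in which the cold photolysate is pumped continuously through a cooled bed of AgNO3 on silica. The strained E-alkenes bind silver and are held back as the silver nitrate complex of the triene F1, while the unstrained diene 18 passes through and returns to the lamp. The equilibrium is thereby drained and the triene is shielded from light. Shaking the loaded silica at −30 °C with cold brine and Et2O precipitates AgCl and liberates 19 for step 16.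

2. Step 9. The ene reaction may be too slow at an alkene deactivated by the lactone carbonyl and two allylic acyloxy groups. At the temperature then required, attack at the ring A allylic C3–H, loss of the silyl ether or over-oxidation at C8 may take over. The fallback sets out from 9 and comes back at 16, replacing steps 7–9, 11 and 12. Wohl–Ziegler bromination of enone 9 (NBS, AIBN, PhCF3, 80 °C) abstracts the only allylic hydrogen that is not on an oxygen-bearing carbon. Bromine is delivered axially, as in kinetic γ-bromination of cyclic enones, to give 13-acetoxy-8β-bromo-4α-methyl-3-oxo-5αH-eudesma-1,7(11)-dien-12,6α-olide F2. Acid 14 is converted with Cs2CO3 into cesium (S)-2-methyloxirane-2-carboxylate F3. This salt displaces the allylic bromide in DMF at 0 °C with inversion to give the 8α-epoxy ester enone F4. Luche reduction of F4, as in step 7, gives 16.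

3. Step 11. The axial 8β-oxygen is syn-axial to C14, so its activation may be slow. Once it is activated, antiperiplanar loss with 9α-H to a cross-ring conjugated dienolide may outrun substitution. The fallback sets out from 12 and comes back at 15. Dess–Martin oxidation gives the 8-ketone F5. Oxazaborolidine-catalysed (CBS) reduction with (R)-Me-CBS and catecholborane at −78 °C uses reagent control to deliver hydride to the β face and gives the 8α-alcohol F6. Steglich esterification of F6 with 14 (DCC, DMAP cat., CH2Cl2, 0 °C) proceeds with retention at C8 and gives 15.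

Further compounds
F1 | step 15 | silver nitrate complex of triene 19 | CC(=O)OCC1=C2[C@@H](OC(=O)[C@@](C)(O)CCl)C/C(C)=C/C=C\C(C)=C\[C@H]2OC1=O.[Ag+].[O-][N+](=O)[O-]
F2 | step 9 | 13-acetoxy-8β-bromo-4α-methyl-3-oxo-5αH-eudesma-1,7(11)-dien-12,6α-olide | CC(=O)OCC1=C2[C@H](Br)C[C@@]3(C)C=CC(=O)[C@@H](C)[C@@H]3[C@H]2OC1=O
F3 | step 9 | cesium (S)-2-methyloxirane-2-carboxylate | [Cs+].[O-]C(=O)[C@@]1(C)OC1
F4 | step 9 | 13-acetoxy-8α-[(S)-2-methyloxirane-2-carbonyloxy]-4α-methyl-3-oxo-5αH-eudesma-1,7(11)-dien-12,6α-olide | CC(=O)OCC1=C2[C@@H](OC(=O)[C@@]4(C)OC4)C[C@@]3(C)C=CC(=O)[C@@H](C)[C@@H]3[C@H]2OC1=O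
F5 | step 11 | 13-acetoxy-8-oxo-3β-(tert-butyldimethylsilyloxy)-4α-methyl-5αH-eudesma-1,7(11)-dien-12,6α-olide | CC(=O)OCC1=C2C(=O)C[C@@]3(C)C=C[C@H](O[Si](C)(C)C(C)(C)C)[C@@H](C)[C@@H]3[C@H]2OC1=O
F6 | step 11 | 13-acetoxy-8α-hydroxy-3β-(tert-butyldimethylsilyloxy)-4α-methyl-5αH-eudesma-1,7(11)-dien-12,6α-olide | CC(=O)OCC1=C2[C@@H](O)C[C@@]3(C)C=C[C@H](O[Si](C)(C)C(C)(C)C)[C@@H](C)[C@@H]3[C@H]2OC1=O
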